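**Retrosynthetic overview**
1. The last step is hydrogenolysis of ten benzyl ethers (20 → 21). Before it, ionic hydrogenation of the C2 hemiketal 18 places H-2 anti to the C3 gallate, which gives the 2,3-cis flavan.
2. The key disconnection is C8 of the benzotropolone / C2 of the gallate-bearing pyran ring, with that ring taken back to the lactone level. (R)-3-Galloyloxydihydrocoumarin 16 and benzotropolon-8-yl boronate 6 are joined by Pd–NHC insertion into C2(acyl)–O1, aryl transfer and re-closure of the pyran ring.
3. Enabling feature: C2 of the pyran ring carries O1, and O1 is the phenolic oxygen on C8a of the A ring. With C2 as a carbonyl this is an aryl ester, the only one in either half. After coupling, the O1 phenol is still held through C4–C4a and closes back onto C2.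
4. Half 6: the seven-membered ring is made from two benzene rings by oxidative coupling of the catechol B ring of (−)-epicatechin with 5-bromopyrogallol (loss of CO2). This puts Br on C8 and brings in two stereocentres.
5. Half 16: methyl (R)-glycidate (L-serine chiral pool) supplies C4–C3–C2 and the C3 stereocentre. Ring order: tropolone ring, then lactone (pyran) ring, then pyran ring re-closed on C2.

Key step: step 9

Assumption: benzylation of the tropolone unit is taken to occur on O6 (5-oxo form); the O5 regioisomer would react alike, both give the same tropolone on debenzylation, and tropolone tautomers count as one compound.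

**Step 1**
Reactants: 1 5-bromo-1,2,3-trimethoxybenzene
Product: 2 5-bromobenzene-1,2,3-triol (5-bromopyrogallol)
Conditions: BBr3, CH2Cl2, −78 °C → rt; then H2O
Reagents that add atoms: none
Why: BBr3 cleavage of aryl methyl ethers should free the three phenols without touching the aryl bromide, and no stereocentre is involved.

**Step 2**
Reactants: 2 5-bromopyrogallol; 3 (−)-epicatechin
Product: 4 (2R,3R)-2-(8-bromo-3,4,6-trihydroxy-5-oxo-5H-benzo[7]annulen-1-yl)chromane-3,5,7-triol
Conditions: horseradish peroxidase, H2O2 (slow addition), pH 5 citrate–phosphate buffer/acetone, rt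
Reagents that add atoms: none
Why: In this biomimetic oxidative benzotropolone synthesis (purpurogallin-type coupling) the B-ring o-quinone of 3 is attacked by 2 (Michael addition, carbonyl addition to a bicyclo[3.2.1] adduct, hydration, decarboxylation), which turns the Br-bearing C5 of 2 into C8 of the tropolone ring and leaves C2 and C3 of the flavan untouched.

**Step 3**
Reactants: 4 bromobenzotropolone hexaol
Product: 5 (2R,3R)-5,7-bis(benzyloxy)-2-[3,4,6-tris(benzyloxy)-8-bromo-5-oxo-5H-benzo[7]annulen-1-yl]chroman-3-ol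
Conditions: BnBr, K2CO3, DMF, 0 °C → rt
Reagents that add atoms: benzyl bromide BrCc1ccccc1
Why: In this Williamson etherification carbonate deprotonates only the four phenols and the tropolone OH, so the aliphatic C3 alcohol stays free, and it needs no protection because the gallate arrives already attached to the other half.

**Step 4**
Reactants: 5 penta-O-benzyl bromide
Product: 6 8-(pinacolatoboryl) analogue of 5
Conditions: B2pin2, PdCl2(dppf) (5 mol %), KOAc, 1,4-dioxane, 80 °C
Reagents that add atoms: bis(pinacolato)diboron CC1(C)OB(OC1(C)C)B1OC(C)(C)C(C)(C)O1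
Why: Miyaura borylation of the C8–Br bond, the only C–halogen bond, should proceed under weakly basic conditions that the free alcohol, the benzyl ethers and the tropolone ether tolerate.

**Step 5**
Reactants: 7 3,5-bis(benzyloxy)phenol
Product: 8 1,3-bis(benzyloxy)-5-(methoxymethoxy)benzene
Conditions: NaH, MOMCl, THF, 0 °C
Reagents that add atoms: chloromethyl methyl ether COCCl
Why: O-Alkylation of the phenoxide installs an acetal that marks the future O1 and acts as the strongest ortho-directing group on the ring.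

**Step 6**
Reactants: 8 MOM ether; 9 methyl (R)-glycidate
Product: 12 methyl (R)-3-[2,4-bis(benzyloxy)-6-(methoxymethoxy)phenyl]-2-hydroxypropanoate, via aryllithium 10 (not isolated), via arylmagnesium bromide 11 (not isolated)
Conditions: n-BuLi, THF, 0 °C; MgBr2·OEt2, −40 °C; CuI (10 mol %), then 9, −40 → −10 °C; aq. NH4Cl
Reagents that add atoms: none
Why: Directed ortho-metalation at the position flanked by OMOM and OBn (MOM chelation) is followed by copper-catalysed SN2 opening of the glycidate at its unsubstituted carbon, so the carbinol stereocentre (future C3, R) comes unchanged from 9.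

**Step 7**
Reactants: 12 hydroxy ester
Product: 14 (R)-5,7-bis(benzyloxy)-3-hydroxychroman-2-one, via phenolic hydroxy ester 13 (not isolated)
Conditions: p-TsOH·H2O (5 mol %), MeOH, 45 °C; then toluene, 80 °C (MeOH distilled off)
Reagents that add atoms: none
Why: Acid-catalysed acetal exchange removes the MOM group and the freed phenol lactonises (6-exo-trig transesterification) without touching the C3 stereocentre.

**Step 8**
Reactants: 14 hydroxy lactone; 15 3,4,5-tris(benzyloxy)benzoic acid
Product: 16 (R)-5,7-bis(benzyloxy)-2-oxochroman-3-yl 3,4,5-tris(benzyloxy)benzoate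
Conditions: DCC, DMAP (cat.), CH2Cl2, 0 °C → rt
Reagents that add atoms: none
Why: Steglich esterification acylates the only free OH on oxygen, so the configuration at C3 is retained.

**Step 9**
Reactants: 16 lactone gallate; 6 benzotropolon-8-yl boronate
Product: 18 (3R)-5,7-bis(benzyloxy)-2-hydroxy-2-{3,4,6-tris(benzyloxy)-1-[(2R,3R)-5,7-bis(benzyloxy)-3-hydroxychroman-2-yl]-5-oxo-5H-benzo[7]annulen-8-yl}chroman-3-yl 3,4,5-tris(benzyloxy)benzoate (hemiketal, both C2 epimers), via keto phenol 17 (not isolated)
Conditions: [Pd(IPr)(cinnamyl)Cl] (5 mol %), K2CO3 (10 mol %, precatalyst activation), H2O (2 equiv), toluene, 60 °C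
Reagents that add atoms: none
Why: Proposed new method: Pd(0)–IPr should insert into the C2(acyl)–O1 bond of 16, the only aryl ester in either partner and one made more electrophilic by the α-galloyloxy group, to give an acyl–Pd–aryloxide chelate whose own aryloxide (not an added base) activates the boronate for transfer of C8, and reductive elimination then makes the C8–C2 bond as ketone 17. The closest known reaction types are the Pd–NHC Suzuki–Miyaura acylation of phenyl esters by C(acyl)–O cleavage and the base-free coupling of phenyl trifluoroacetate with arylboronic acids, neither of which has been shown on a lactone or with a tropolonyl boronate. The opened pyran ring closes again in the same flask by 6-exo-trig addition of the freed O1 phenol to the electron-poor tropolonyl ketone, giving hemiketal 18. The new hemiketal centre C2 forms under thermodynamic control as an epimer mixture and needs no control because step 10 flattens it, while C3 is a spectator whose configuration is protected by the near-neutral medium. The selectivity needed is acyl C–O insertion at the lactone only, and it is secured because the gallate is an alkyl ester, the tropolone ether is a vinylogous ester, the benzyl ethers are inert to Pd–NHC at 60 °C, and decarbonylation of an α-oxyalkyl acyl–Pd species is slow at this temperature.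

**Step 10**
Reactants: 18 hemiketal
Product: 20 deca-O-benzyl ether of the target with (2R,3R) configuration in the new flavan unit, via trimethylsilyl ether 19 (not isolated)
Conditions: Et3SiH (10 equiv), TMSOTf (4 equiv), CH2Cl2, −78 → −30 °C; then 10 % citric acid, MeOH–THF, rt
Reagents that add atoms: none
Why: In this ionic hydrogenation of a 2-aryl hemiketal (the lactol reduction of C-aryl glycoside synthesis, a reductive etherification) TMSOTf ionises C2–OH with help from the neighbouring gallate carbonyl, and Et3SiH attacks the oxocarbenium/dioxolenium ion from the face opposite the pseudoaxial C3 gallate, so H-2 ends trans and the tropolone ring cis to O3, which sets (2R).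

**Step 11**
Reactants: 20 deca-O-benzyl ether
Product: 21 target (theaflavin monogallate with the gallate on the flavan unit carried by the seven-membered ring)
Conditions: H2 (1 atm), 20 % Pd(OH)2/C, THF–MeOH, rt; filtration under argon
Reagents that add atoms: none
Why: Catalytic hydrogenolysis should cleave all ten O-benzyl groups under neutral conditions that leave the gallate ester, the two pyran C2–O1 bonds and the four stereocentres untouched.

**Compound list**
1 | 5-bromo-1,2,3-trimethoxybenzene | COc1cc(Br)cc(OC)c1OC | starting material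
2 | 5-bromobenzene-1,2,3-triol | Oc1cc(Br)cc(O)c1O | intermediate
3 | (−)-epicatechin | O[C@@H]1Cc2c(O)cc(O)cc2O[C@@H]1c1ccc(O)c(O)c1 | starting material
4 | 8-bromobenzotropolone carrying the epicatechin A/C rings at C1 | Brc1cc(=O)c(O)c2c(O)c(O)cc([C@H]3Oc4cc(O)cc(O)c4C[C@H]3O)c2c1 | intermediate
5 | penta-O-benzyl ether of 4 (free C3 alcohol) | O=C1C(OCc9ccccc9)=CC(Br)=Cc2c([C@H]3Oc4cc(OCc9ccccc9)cc(OCc9ccccc9)c4C[C@H]3O)cc(OCc9ccccc9)c(OCc9ccccc9)c21 | intermediate
6 | benzotropolon-8-yl pinacol boronate | O=C1C(OCc9ccccc9)=CC(B5OC(C)(C)C(C)(C)O5)=Cc2c([C@H]3Oc4cc(OCc9ccccc9)cc(OCc9ccccc9)c4C[C@H]3O)cc(OCc9ccccc9)c(OCc9ccccc9)c21 | intermediate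
7 | 3,5-bis(benzyloxy)phenol | Oc1cc(OCc2ccccc2)cc(OCc2ccccc2)c1 | starting material
8 | 1,3-bis(benzyloxy)-5-(methoxymethoxy)benzene | COCOc1cc(OCc2ccccc2)cc(OCc2ccccc2)c1 | intermediate
9 | methyl (R)-glycidate | COC(=O)[C@H]1CO1 | starting material
10 | 2,4-bis(benzyloxy)-6-(methoxymethoxy)phenyllithium | [Li]c1c(OCOC)cc(OCc2ccccc2)cc1OCc1ccccc1 | intermediate
11 | 2,4-bis(benzyloxy)-6-(methoxymethoxy)phenylmagnesium bromide | Br[Mg]c1c(OCOC)cc(OCc2ccccc2)cc1OCc1ccccc1 | intermediate
12 | methyl (R)-3-[2,4-bis(benzyloxy)-6-(methoxymethoxy)phenyl]-2-hydroxypropanoate | COC(=O)[C@H](O)Cc1c(OCOC)cc(OCc2ccccc2)cc1OCc1ccccc1 | intermediate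
13 | methyl (R)-3-[2,4-bis(benzyloxy)-6-hydroxyphenyl]-2-hydroxypropanoate | COC(=O)[C@H](O)Cc1c(O)cc(OCc2ccccc2)cc1OCc1ccccc1 | intermediate
14 | (R)-5,7-bis(benzyloxy)-3-hydroxychroman-2-one | O[C@@H]1Cc2c(OCc3ccccc3)cc(OCc3ccccc3)cc2OC1=O | intermediate
15 | 3,4,5-tris(benzyloxy)benzoic acid | OC(=O)c1cc(OCc2ccccc2)c(OCc2ccccc2)c(OCc2ccccc2)c1 | starting material
16 | (R)-5,7-bis(benzyloxy)-2-oxochroman-3-yl 3,4,5-tris(benzyloxy)benzoate | O=C(O[C@@H]1Cc2c(OCc3ccccc3)cc(OCc3ccccc3)cc2OC1=O)c1cc(OCc2ccccc2)c(OCc2ccccc2)c(OCc2ccccc2)c1 | intermediate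
17 | (R)-keto phenol (open form: benzotropolon-8-yl ketone, α-gallate, free O1 phenol) | O=C(O[C@H](Cc1c(O)cc(OCc9ccccc9)cc1OCc9ccccc9)C(=O)C2=Cc3c([C@H]4Oc5cc(OCc9ccccc9)cc(OCc9ccccc9)c5C[C@H]4O)cc(OCc9ccccc9)c(OCc9ccccc9)c3C(=O)C(OCc9ccccc9)=C2)c6cc(OCc9ccccc9)c(OCc9ccccc9)c(OCc9ccccc9)c6 | intermediate
18 | (3R)-2-hydroxyflavan-type hemiketal (C2 epimers) | O=C(O[C@@H]1Cc2c(OCc9ccccc9)cc(OCc9ccccc9)cc2OC1(O)C3=Cc4c([C@H]5Oc6cc(OCc9ccccc9)cc(OCc9ccccc9)c6C[C@H]5O)cc(OCc9ccccc9)c(OCc9ccccc9)c4C(=O)C(OCc9ccccc9)=C3)c7cc(OCc9ccccc9)c(OCc9ccccc9)c(OCc9ccccc9)c7 | intermediate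
19 | O-trimethylsilyl ether of 20 (on the free C3 alcohol of the epicatechin-derived unit) | O=C(O[C@@H]1Cc2c(OCc9ccccc9)cc(OCc9ccccc9)cc2O[C@@H]1C3=Cc4c([C@H]5Oc6cc(OCc9ccccc9)cc(OCc9ccccc9)c6C[C@H]5O[Si](C)(C)C)cc(OCc9ccccc9)c(OCc9ccccc9)c4C(=O)C(OCc9ccccc9)=C3)c7cc(OCc9ccccc9)c(OCc9ccccc9)c(OCc9ccccc9)c7 | intermediate
20 | deca-O-benzyl ether of the target | O=C(O[C@@H]1Cc2c(OCc9ccccc9)cc(OCc9ccccc9)cc2O[C@@H]1C3=Cc4c([C@H]5Oc6cc(OCc9ccccc9)cc(OCc9ccccc9)c6C[C@H]5O)cc(OCc9ccccc9)c(OCc9ccccc9)c4C(=O)C(OCc9ccccc9)=C3)c7cc(OCc9ccccc9)c(OCc9ccccc9)c(OCc9ccccc9)c7 | intermediate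
21 | CNP0488827.1 (theaflavin monogallate) | O=C(O[C@@H]1Cc2c(O)cc(O)cc2O[C@@H]1c1cc(=O)c(O)c2c(O)c(O)cc([C@H]3Oc4cc(O)cc(O)c4C[C@H]3O)c2c1)c1cc(O)c(O)c(O)c1 | target

**Step count**
Total: 11 steps. Longest linear sequence: 7 steps (steps 1–4 then 9–11, or steps 5–11).

**Steps most likely to fail**

1. Step 9.
   - Risk: oxidative addition into the lactone may be too slow because its aryloxide is electron-rich. Lactone hydrolysis, protodeboronation or enolisation at C3 (erosion of configuration) could then take over.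
   - Fallback (known chemistry): a neutral Liebeskind–Srogl ketone synthesis, setting out from 16 and 6.
     - Ring opening of 16 with Me2AlSEt (AlMe3/EtSH, CH2Cl2, −20 °C) should give the phenolic S-ethyl thioester F1.
     - F1 is silylated at once (TBSCl, imidazole) to the O-TBS thioester F2.
     - Boronate 6 is converted with NaIO4/NH4OAc (acetone–water) into the boronic acid F3.
     - F2 and F3 with Pd2(dba)3, tri(2-furyl)phosphine and CuTC in THF at 50 °C should give the O-TBS ketone F4.
     - TBAF/AcOH frees the phenol, and the route is rejoined at 18.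

2. Step 10.
   - Risk: the Lewis acid may be held by the basic tropolone carbonyl, so ionisation at C2 could be sluggish. The cation may also lose H-3, which would erase the C3 configuration, or the other pyran ring may open reductively.
   - Fallback: avoid the cation altogether, setting out from 18 through its open form 17.
     - Corey–Bakshi–Shibata reduction ((S)-Me-CBS, catecholborane, toluene, −78 °C) should give the (1S,2R)-hydroxy gallate F5.
     - Mitsunobu etherification (PPh3, DIAD, THF, 0 °C) closes O1–C2 by SN2 inversion. The electron-poor tropolone ring favours this pathway.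
     - The route is rejoined at 20.

3. Step 11.
   - Risk: partial saturation of the seven-membered ring, stalling of the tenfold hydrogenolysis as the freed tropolone and catechol chelators poison the catalyst, and air oxidation during work-up.
   - Fallback: non-reductive debenzylation by cation capture. From 20, BCl3 with pentamethylbenzene as benzyl-cation scavenger (CH2Cl2, −78 °C, MeOH quench) leads directly to 21 without any new isolated compound.

**Further compounds**
F1 | step 9 | S-ethyl (R)-3-[2,4-bis(benzyloxy)-6-hydroxyphenyl]-2-[3,4,5-tris(benzyloxy)benzoyloxy]propanethioate | O=C(O[C@H](Cc1c(O)cc(OCc9ccccc9)cc1OCc9ccccc9)C(=O)SCC)c6cc(OCc9ccccc9)c(OCc9ccccc9)c(OCc9ccccc9)c6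
F2 | step 9 | O-TBS ether of F1 | O=C(O[C@H](Cc1c(O[Si](C)(C)C(C)(C)C)cc(OCc9ccccc9)cc1OCc9ccccc9)C(=O)SCC)c6cc(OCc9ccccc9)c(OCc9ccccc9)c(OCc9ccccc9)c6
F3 | step 9 | benzotropolon-8-ylboronic acid corresponding to 6 | O=C1C(OCc9ccccc9)=CC(B(O)O)=Cc2c([C@H]3Oc4cc(OCc9ccccc9)cc(OCc9ccccc9)c4C[C@H]3O)cc(OCc9ccccc9)c(OCc9ccccc9)c21
F4 | step 9 | O-TBS ether of keto phenol 17 | O=C(O[C@H](Cc1c(O[Si](C)(C)C(C)(C)C)cc(OCc9ccccc9)cc1OCc9ccccc9)C(=O)C2=Cc3c([C@H]4Oc5cc(OCc9ccccc9)cc(OCc9ccccc9)c5C[C@H]4O)cc(OCc9ccccc9)c(OCc9ccccc9)c3C(=O)C(OCc9ccccc9)=C2)c6cc(OCc9ccccc9)c(OCc9ccccc9)c(OCc9ccccc9)c6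
F5 | step 10 | (1S,2R)-1-hydroxy compound from reduction of 17 | O=C(O[C@H](Cc1c(O)cc(OCc9ccccc9)cc1OCc9ccccc9)[C@@H](O)C2=Cc3c([C@H]4Oc5cc(OCc9ccccc9)cc(OCc9ccccc9)c5C[C@H]4O)cc(OCc9ccccc9)c(OCc9ccccc9)c3C(=O)C(OCc9ccccc9)=C2)c6cc(OCc9ccccc9)c(OCc9ccccc9)c(OCc9ccccc9)c6
F0 | step 11 | none | none
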